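**Assumption:** starting materials 1, 3, 6, 10 and 14 are bought as single isomers; catalyst-bound species of catalytic cycles (Pd, Cu, Ru) are described in the Why lines and carry no number.

**Retrosynthetic overview**
1. Target 19 ⇒ enyne diol 18: the γ-lactone (the only ring, formed last) comes from a Ru-catalysed oxidative cycloisomerisation in which the dienyl group shifts 1,2 along the alkyne (C2–O bond, C3–C1′ bond and C3 stereocentre in one step).
2. 18 ⇒ terminal alkyne 9 + alkenyl iodide 17 (Sonogashira).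
3. 9 ⇒ dienal 5 + (R)-butynyl mesylate 7 (anti-selective allenylindium addition; sets C4 and C5).
4. 5 ⇒ enal 4 (Wittig) ⇒ (R)-3-methylhept-1-ene 2 + crotonaldehyde 3 (cross-metathesis) ⇒ bromoheptene 1 (Cu-catalysed asymmetric allylic methylation).
5. 17 ⇒ iododienal 13 + butenone 14 (reductive syn-aldol) ⇒ pentenynol 10 (methylalumination/iodination, then oxidation).

**Route**

Step 1
Reactants: 1 (E)-1-bromohept-2-ene
Product: 2 (R)-3-methylhept-1-ene
Conditions: MeMgBr (1.2 equiv), CuBr·SMe2 (1 mol%), (R,R)-Taniaphos (1.2 mol%), CH2Cl2, −78 °C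
Reagents that add atoms: methylmagnesium bromide, C[Mg]Br
Why: Cu-catalysed asymmetric allylic alkylation (SN2′): the chiral methylcopper species attacks the γ-carbon of the E-allylic bromide anti to bromide on one enantiotopic face and gives the branched (R)-alkene; the (R,R) ligand is assigned by analogy with cinnamyl bromide, and its antipode is used if the opposite sense is found.

Step 2
Reactants: 2 (R)-3-methylhept-1-ene; 3 (E)-but-2-enal
Product: 4 (R,E)-4-methyloct-2-enal
Conditions: Hoveyda–Grubbs II (3 mol%), 3 (5 equiv), CH2Cl2, 40 °C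
Reagents that add atoms: none
Why: Olefin cross-metathesis of an α-branched terminal alkene with excess enal gives the thermodynamically favoured E-enal and does not touch the allylic stereocentre.

Step 3
Reactants: 4 (R,E)-4-methyloct-2-enal
Product: 5 (2E,4E,6R)-2,6-dimethyldeca-2,4-dienal
Conditions: Ph3P=C(Me)CHO (1.3 equiv), toluene, 90 °C
Reagents that add atoms: 2-(triphenyl-λ5-phosphanylidene)propanal, CC(C=O)=P(c1ccccc1)(c1ccccc1)c1ccccc1
Why: Wittig olefination with a stabilised ylide under neutral conditions gives the E-trisubstituted alkene (>95:5) without epimerising the stereocentre.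

Step 4
Reactants: 6 (R)-but-3-yn-2-ol
Product: 7 (R)-but-3-yn-2-yl methanesulfonate
Conditions: MsCl, Et3N, CH2Cl2, −78 → 0 °C
Reagents that add atoms: methanesulfonyl chloride, CS(=O)(=O)Cl
Why: O-sulfonylation breaks no bond at the stereocentre, so configuration is retained.

Step 5
Reactants: 5 (2E,4E,6R)-2,6-dimethyldeca-2,4-dienal; 7 (R)-but-3-yn-2-yl methanesulfonate
Product: 9 (3S,4S,5E,7E,9R)-3,5,9-trimethyltrideca-5,7-dien-1-yn-4-ol, via allenylindium 8 (not isolated)
Conditions: Pd(dppf)Cl2 (5 mol%), InI (1.4 equiv), THF–HMPA (3:1), 0 °C → rt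
Reagents that add atoms: none
Why: Marshall propargylation: Pd(0) displaces mesylate anti (SN2′), transmetalation gives allenylindium 8, and its cyclic SE2′ addition to the aldehyde forms C3 with net inversion of the mesylate centre (S) and C4 anti to it (S).

Step 6
Reactants: 10 (E)-pent-2-en-4-yn-1-ol
Product: 12 (2E,4E)-5-iodo-4-methylpenta-2,4-dien-1-ol, via alkenylalane 11 (not isolated)
Conditions: Me3Al (3 equiv), Cp2ZrCl2 (0.25 equiv), CH2Cl2, 0 °C → rt; then I2, THF, −30 → 0 °C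
Reagents that add atoms: trimethylaluminium, C[Al](C)C; iodine, II
Why: Negishi Zr-catalysed carboalumination adds Me and Al syn across the terminal alkyne (Me to the internal carbon), and iodinolysis with retention gives the 4E iodide.

Step 7
Reactants: 12 (2E,4E)-5-iodo-4-methylpenta-2,4-dien-1-ol
Product: 13 (2E,4E)-5-iodo-4-methylpenta-2,4-dienal
Conditions: activated MnO2 (15 equiv), CH2Cl2, rt
Reagents that add atoms: none
Why: MnO2 oxidises the allylic alcohol selectively under neutral conditions, with no E/Z erosion and no reaction at the alkenyl iodide.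

Step 8
Reactants: 14 but-3-en-2-one; 13 (2E,4E)-5-iodo-4-methylpenta-2,4-dienal
Product: 17 (3R,4S,5E,7E)-4-hydroxy-8-iodo-3,7-dimethylocta-5,7-dien-2-one, via boron enolate 15 (not isolated), via boron aldolate 16 (not isolated)
Conditions: (+)-Ipc2BH [from (−)-α-pinene] (1.0 equiv), 14 (1.05 equiv), Et2O, 0 °C; then 13, −78 °C; pH 7 buffer, MeOH, 30% H2O2, 0 °C
Reagents that add atoms: none
Why: Reductive aldol: 1,4-hydroboration of s-cis butenone gives the regiodefined (Z)-enolborinate 15, which reacts through a Zimmerman–Traxler chair (syn), the Ipc groups directing attack to the Re face of the aldehyde to give (3R,4S); the facial sense is assigned by analogy with Ipc2B crotyl and Z-enolate reagents.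

Step 9
Reactants: 9 (3S,4S,5E,7E,9R)-3,5,9-trimethyltrideca-5,7-dien-1-yn-4-ol; 17 (3R,4S,5E,7E)-4-hydroxy-8-iodo-3,7-dimethylocta-5,7-dien-2-one
Product: 18 (3R,4S,5E,7E,11S,12S,13E,15E,17R)-4,12-dihydroxy-3,7,11,13,17-pentamethylhenicosa-5,7,13,15-tetraen-9-yn-2-one
Conditions: Pd(PPh3)2Cl2 (3 mol%), CuI (6 mol%), i-Pr2NH (3 equiv), THF (degassed), rt
Reagents that add atoms: none
Why: Sonogashira coupling joins the terminal alkyne and the alkenyl iodide with retention of alkene geometry, and the mild amine at rt tolerates the free alcohols and the β-hydroxy ketone.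

Step 10
Reactants: 18 (3R,4S,5E,7E,11S,12S,13E,15E,17R)-4,12-dihydroxy-3,7,11,13,17-pentamethylhenicosa-5,7,13,15-tetraen-9-yn-2-one
Product: 19 (3S,4S,5S)-3-[(1E,3E,5S,6R)-5-hydroxy-2,6-dimethyl-7-oxoocta-1,3-dien-1-yl]-4-methyl-5-[(2E,4E,6R)-6-methyldeca-2,4-dien-2-yl]oxolan-2-one
Conditions: CpRuCl(dppe) (10 mol%), NaBArF4 (12 mol%), 4-methylpyridine N-oxide (1.5 equiv), PhCl (0.02 M), 80 °C
Reagents that add atoms: 4-methylpyridine N-oxide, Cc1cc[n+]([O-])cc1
Why: Proposed new method: the cationic CpRu(dppe)+ fragment converts the internal enyne into a disubstituted vinylidene by a metal-mediated 1,2-shift of the dienyl group from C9 to C10, the C12 hydroxyl adds to the electrophilic vinylidene carbon to close the five-membered ring, protonation at C10 gives a cyclic Ru oxacarbene whose acidic α-hydrogen lets C3 settle in the all-trans (thermodynamic) arrangement, and O-transfer from the N-oxide releases the lactone; the closest known reactions are the Ru-catalysed cycloisomerisation–oxidation of terminal homopropargylic alcohols to γ-butyrolactones (1,2-H shift) and the Ru-catalysed cycloisomerisation of internal 2-alkynylanilides with 1,2-carbon migration.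

**Compound list**
1 | (E)-1-bromohept-2-ene | CCCC/C=C/CBr | starting material
2 | (R)-3-methylhept-1-ene | CCCC[C@@H](C)C=C | intermediate
3 | (E)-but-2-enal | C/C=C/C=O | starting material
4 | (R,E)-4-methyloct-2-enal | CCCC[C@@H](C)/C=C/C=O | intermediate
5 | (2E,4E,6R)-2,6-dimethyldeca-2,4-dienal | CCCC[C@@H](C)/C=C/C=C(\C)C=O | intermediate
6 | (R)-but-3-yn-2-ol | C#C[C@@H](C)O | starting material
7 | (R)-but-3-yn-2-yl methanesulfonate | C#C[C@@H](C)OS(C)(=O)=O | intermediate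
8 | (P)-buta-1,2-dien-1-yl(iodo)indium methanesulfonate (allenylindium) | CC([H])=[C@@]=C([H])[In](I)OS(C)(=O)=O | intermediate
9 | (3S,4S,5E,7E,9R)-3,5,9-trimethyltrideca-5,7-dien-1-yn-4-ol | CCCC[C@@H](C)/C=C/C=C(\C)[C@@H](O)[C@@H](C)C#C | intermediate
10 | (E)-pent-2-en-4-yn-1-ol | C#C/C=C/CO | starting material
11 | dimethylaluminium (2E,4E)-5-(dimethylalumanyl)-4-methylpenta-2,4-dien-1-olate (alkenylalane) | C[Al](C)OC/C=C/C(C)=C/[Al](C)C | intermediate
12 | (2E,4E)-5-iodo-4-methylpenta-2,4-dien-1-ol | OC/C=C/C(C)=C/I | intermediate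
13 | (2E,4E)-5-iodo-4-methylpenta-2,4-dienal | O=C/C=C/C(C)=C/I | intermediate
14 | but-3-en-2-one | CC(=O)C=C | starting material
15 | (Z)-but-2-en-2-yl (+)-diisopinocampheylborinate (boron enolate) | C/C=C(/C)OB([C@H]1C[C@H]2C[C@@H]([C@@H]1C)C2(C)C)[C@H]1C[C@H]2C[C@@H]([C@@H]1C)C2(C)C | intermediate
16 | (+)-diisopinocampheylborinate of 17 (boron aldolate) | I/C=C(C)/C=C/[C@H](OB([C@H]1C[C@H]2C[C@@H]([C@@H]1C)C2(C)C)[C@H]1C[C@H]2C[C@@H]([C@@H]1C)C2(C)C)[C@@H](C)C(C)=O | intermediate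
17 | (3R,4S,5E,7E)-4-hydroxy-8-iodo-3,7-dimethylocta-5,7-dien-2-one | I/C=C(C)/C=C/[C@H](O)[C@@H](C)C(C)=O | intermediate
18 | (3R,4S,5E,7E,11S,12S,13E,15E,17R)-4,12-dihydroxy-3,7,11,13,17-pentamethylhenicosa-5,7,13,15-tetraen-9-yn-2-one | CCCC[C@@H](C)/C=C/C=C(\C)[C@@H](O)[C@@H](C)C#C/C=C(C)/C=C/[C@H](O)[C@@H](C)C(C)=O | intermediate
19 | (3S,4S,5S)-3-[(1E,3E,5S,6R)-5-hydroxy-2,6-dimethyl-7-oxoocta-1,3-dien-1-yl]-4-methyl-5-[(2E,4E,6R)-6-methyldeca-2,4-dien-2-yl]oxolan-2-one | CCCC[C@@H](C)/C=C/C=C(\C)[C@H]1OC(=O)[C@@H](/C=C(C)/C=C/[C@H](O)[C@@H](C)C(C)=O)[C@@H]1C | target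

**Totals**
Total step count: 10. Longest linear sequence: 6 steps (1, 2, 3, 5, 9, 10).

**Three steps most likely to fail**

Step 10 (new Ru-catalysed migratory oxidative lactonisation). The 1,2-carbon shift may be slow, the polyene may not survive 80 °C with a cationic metal, and C3 may form as the cis epimer or isomerise into conjugation. The fallback uses known chemistry, sets out from 9 and comes back at 19. The terminal alkyne of 9 is cyclised by the known Ru-catalysed cycloisomerisation–oxidation (CpRu(cod)Cl, tri(2-furyl)phosphine, N-hydroxysuccinimide, Bu4NBr, NaHCO3, DMF–H2O, 95 °C) to (4S,5S)-4-methyl-5-[(2E,4E,6R)-6-methyldeca-2,4-dien-2-yl]oxolan-2-one F1. In parallel, 12 is silylated (TBSCl, imidazole) to tert-butyl{[(2E,4E)-5-iodo-4-methylpenta-2,4-dien-1-yl]oxy}dimethylsilane F2. The zinc enolate of F1 (LiHMDS, then ZnCl2, THF) is α-alkenylated with F2 under Pd catalysis (Pd(dba)2, Q-Phos, rt), trans to the C4 methyl, giving (3S,4S,5S)-3-[(1E,3E)-5-{[tert-butyl(dimethyl)silyl]oxy}-2-methylpenta-1,3-dien-1-yl]-4-methyl-5-[(2E,4E,6R)-6-methyldeca-2,4-dien-2-yl]oxolan-2-one F3. HF·pyridine gives (3S,4S,5S)-3-[(1E,3E)-5-hydroxy-2-methylpenta-1,3-dien-1-yl]-4-methyl-5-[(2E,4E,6R)-6-methyldeca-2,4-dien-2-yl]oxolan-2-one F4, and MnO2 gives (2E,4E)-4-methyl-5-{(3S,4S,5S)-4-methyl-5-[(2E,4E,6R)-6-methyldeca-2,4-dien-2-yl]-2-oxooxolan-3-yl}penta-2,4-dienal F5. The reductive aldol of step 8 (14, (+)-Ipc2BH) on F5 then gives 19.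

Step 8 (reductive aldol). 1,2- versus 1,4-hydroboration of butenone, butenone polymerisation and the level of enantiofacial control are uncertain, and the facial sense is assigned by analogy. The fallback sets out from 13 and comes back at 17. An Evans syn-aldol of 13 with the dibutylboron (Z)-enolate of (R)-4-benzyl-3-propanoyl-1,3-oxazolidin-2-one (Bu2BOTf, i-Pr2NEt, CH2Cl2, −78 → 0 °C) gives (4R)-4-benzyl-3-[(2R,3S,4E,6E)-3-hydroxy-7-iodo-2,6-dimethylhepta-4,6-dienoyl]-1,3-oxazolidin-2-one F6. Transamidation (MeONHMe·HCl, Me3Al) gives (2R,3S,4E,6E)-3-hydroxy-7-iodo-N-methoxy-N,2,6-trimethylhepta-4,6-dienamide F7, and MeMgBr (THF, 0 °C) gives 17.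

Step 5 (allenylindium propargylation). The anti:syn ratio and the ee with the α-branched dienal may be moderate, and Pd(0) may engage the dienal. The fallback sets out from 5 and comes back at 9. An Ir-catalysed transfer-hydrogenative carbonyl propargylation uses the 1,3-enyne (but-3-en-1-yn-1-yl)tri(propan-2-yl)silane as allenyl-metal surrogate ([Ir(cod)Cl]2, SEGPHOS-type ligand of the enantiomer giving 3S,4S, HCO2H as reductant, THF, 60 °C). It gives the anti adduct (3S,4S,5E,7E,9R)-3,5,9-trimethyl-1-[tri(propan-2-yl)silyl]trideca-5,7-dien-1-yn-4-ol F8 under catalyst control, and TBAF (THF, 0 °C) removes the silyl group to give 9.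

**Further compounds**
F1 | step 10 | (4S,5S)-4-methyl-5-[(2E,4E,6R)-6-methyldeca-2,4-dien-2-yl]oxolan-2-one | CCCC[C@@H](C)/C=C/C=C(\C)[C@H]1OC(=O)C[C@@H]1C
F2 | step 10 | tert-butyl{[(2E,4E)-5-iodo-4-methylpenta-2,4-dien-1-yl]oxy}dimethylsilane | CC(C)(C)[Si](C)(C)OC/C=C/C(C)=C/I
F3 | step 10 | (3S,4S,5S)-3-[(1E,3E)-5-{[tert-butyl(dimethyl)silyl]oxy}-2-methylpenta-1,3-dien-1-yl]-4-methyl-5-[(2E,4E,6R)-6-methyldeca-2,4-dien-2-yl]oxolan-2-one | CCCC[C@@H](C)/C=C/C=C(\C)[C@H]1OC(=O)[C@@H](/C=C(C)/C=C/CO[Si](C)(C)C(C)(C)C)[C@@H]1C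
F4 | step 10 | (3S,4S,5S)-3-[(1E,3E)-5-hydroxy-2-methylpenta-1,3-dien-1-yl]-4-methyl-5-[(2E,4E,6R)-6-methyldeca-2,4-dien-2-yl]oxolan-2-one | CCCC[C@@H](C)/C=C/C=C(\C)[C@H]1OC(=O)[C@@H](/C=C(C)/C=C/CO)[C@@H]1C
F5 | step 10 | (2E,4E)-4-methyl-5-{(3S,4S,5S)-4-methyl-5-[(2E,4E,6R)-6-methyldeca-2,4-dien-2-yl]-2-oxooxolan-3-yl}penta-2,4-dienal | CCCC[C@@H](C)/C=C/C=C(\C)[C@H]1OC(=O)[C@@H](/C=C(C)/C=C/C=O)[C@@H]1C
F6 | step 8 | (4R)-4-benzyl-3-[(2R,3S,4E,6E)-3-hydroxy-7-iodo-2,6-dimethylhepta-4,6-dienoyl]-1,3-oxazolidin-2-one | I/C=C(C)/C=C/[C@H](O)[C@@H](C)C(=O)N1[C@H](Cc2ccccc2)COC1=O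
F7 | step 8 | (2R,3S,4E,6E)-3-hydroxy-7-iodo-N-methoxy-N,2,6-trimethylhepta-4,6-dienamide | I/C=C(C)/C=C/[C@H](O)[C@@H](C)C(=O)N(C)OC
F8 | step 5 | (3S,4S,5E,7E,9R)-3,5,9-trimethyl-1-[tri(propan-2-yl)silyl]trideca-5,7-dien-1-yn-4-ol | CCCC[C@@H](C)/C=C/C=C(\C)[C@@H](O)[C@@H](C)C#C[Si](C(C)C)(C(C)C)C(C)C
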